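**Retrosynthetic overview**
1. The target ⇐ its ring B O‑tosylate 13 (S–O hydrolysis, last step).
2. 13 ⇐ open‑chain deoxybenzoin 8 + prenal 9 in one pot: fluoride‑triggered intramolecular SNAr closes the oxepine, then Knoevenagel condensation/oxa‑6π electrocyclisation closes the 2H‑pyran.
3. 8 ⇐ palladium‑catalysed ketone α‑arylation of ring B methyl ketone 7 with ring A bromide 5.
4. 5 ⇐ 4,6‑dibromoresorcinol 1 (bis‑silylation, mono Br/Li exchange, prenylation); 7 ⇐ 2'‑fluoro‑4'‑hydroxyacetophenone 6.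
5. Ring order: benzene rings A and B are bought; oxepine ring, then pyran ring, both in step 5.

Assumption: the target SMILES has no stereocentre and no stereogenic double bond outside rings, so the compound is achiral and no enantiocontrol is needed. EDDA = ethylenediammonium diacetate; TIPS = triisopropylsilyl; Ts = 4‑methylbenzenesulfonyl.

**Step 1**
Reactants: 1 4,6‑dibromobenzene‑1,3‑diol
Product: 2 1,5‑dibromo‑2,4‑bis(triisopropylsilyloxy)benzene
Conditions: TIPSCl (2.4 equiv), imidazole (5 equiv), DMF, rt to 40 °C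
Reagents that add atoms: chlorotri(propan‑2‑yl)silane (TIPSCl), CC(C)[Si](Cl)(C(C)C)C(C)C
Why: Imidazole‑promoted O‑silylation masks both phenols with a group that resists anionic O‑to‑C silyl migration in step 2 and is removed by fluoride in step 5.

**Step 2**
Reactants: 2 1,5‑dibromo‑2,4‑bis(triisopropylsilyloxy)benzene; 3 1‑bromo‑3‑methylbut‑2‑ene (prenyl bromide)
Product: 5 1‑bromo‑5‑(3‑methylbut‑2‑en‑1‑yl)‑2,4‑bis(triisopropylsilyloxy)benzene, via aryllithium 4 (not isolated)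
Conditions: n‑BuLi (1.0 equiv), THF, −78 °C; then CuBr·SMe2 (10 mol %), 3 (1.3 equiv), −78 °C to 0 °C
Reagents that add atoms: none
Why: Halogen–lithium exchange at one of two symmetry‑equivalent bromines gives a single aryllithium, and its SN2 allylation at the primary carbon of prenyl bromide (monovalent copper catalysis) gives the linear prenyl arene.

**Step 3**
Reactants: 6 1‑(2‑fluoro‑4‑hydroxyphenyl)ethan‑1‑one
Product: 7 4‑acetyl‑3‑fluorophenyl 4‑methylbenzenesulfonate
Conditions: TsCl (1.1 equiv), Et3N (1.5 equiv), DMAP (5 mol %), CH2Cl2, 0 °C to rt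
Reagents that add atoms: 4‑methylbenzenesulfonyl chloride (TsCl), Cc1ccc(cc1)S(Cl)(=O)=O
Why: O‑sulfonylation gives a phenol mask with no acidic hydrogens that is inert to the palladium catalyst and to fluoride, and keeps ring B electron‑poor for the later SNAr.

**Step 4**
Reactants: 5 1‑bromo‑5‑(3‑methylbut‑2‑en‑1‑yl)‑2,4‑bis(triisopropylsilyloxy)benzene; 7 4‑acetyl‑3‑fluorophenyl 4‑methylbenzenesulfonate (1.3 equiv)
Product: 8 1‑(2‑fluoro‑4‑tosyloxyphenyl)‑2‑[5‑(3‑methylbut‑2‑en‑1‑yl)‑2,4‑bis(triisopropylsilyloxy)phenyl]ethan‑1‑one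
Conditions: Pd2(dba)3 (2.5 mol %), Xantphos (6 mol %), K3PO4 (2.5 equiv), toluene, 90 °C, Ar
Reagents that add atoms: none
Why: Buchwald–Hartwig‑type palladium‑catalysed α‑arylation of the methyl ketone, where the ortho‑substituted bromide stops at mono‑arylation, the aryl fluoride and aryl tosylate are not touched by zerovalent palladium with this ligand, and K3PO4 spares the silyl ethers.

**Step 5**
Reactants: 8 1‑(2‑fluoro‑4‑tosyloxyphenyl)‑2‑[5‑(3‑methylbut‑2‑en‑1‑yl)‑2,4‑bis(triisopropylsilyloxy)phenyl]ethan‑1‑one; 9 3‑methylbut‑2‑enal (prenal)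
Product: 13 ring B 4‑methylbenzenesulfonate of the target, via free bisphenol ketone 10 (not isolated), via oxepinone tosylate 11 (not isolated), via Z oxatriene 12 (not isolated)
Conditions: CsF (3 equiv), DMF (0.02 M), 70 °C, Ar; then AcOH (1.5 equiv), EDDA (0.3 equiv), 9 (2 equiv), 60 °C
Reagents that add atoms: none
Why: Proposed new method: fluoride strips both aryl silyl ethers, the phenoxide ortho to the benzylic CH2 displaces the fluoride activated by the ortho ketone and meta sulfonate in a 7‑membered intramolecular SNAr, and the resulting aryl benzyl ketone (acidic α‑CH2) condenses with prenal under iminium catalysis (Knoevenagel) to oxatriene 12, whose E/Z isomers equilibrate through reversible amine addition so that the Z form closes by thermal oxa‑6π electrocyclisation, favoured by the gem‑dimethyl terminus; the closest known chemistry is the one‑pot SNAr/Knoevenagel assembly of dibenzo[b,f]oxepines and the formal [3+3] Knoevenagel/oxa‑6π annulation of 1,3‑dicarbonyls with enals.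

**Step 6**
Reactants: 13 ring B 4‑methylbenzenesulfonate of the target
Product: 14 target
Conditions: KOH (6 equiv), 1,4‑dioxane/H2O 4:1, 80 °C, Ar; then aq NH4Cl
Reagents that add atoms: none
Why: Hydroxide attacks sulfur of the aryl sulfonate (S–O cleavage, sulfonate ester hydrolysis) and frees the ring B phenol, while the prenyl group, diaryl ether and 2H‑pyran are base‑stable and no stereocentre exists to scramble.

**Compound list**
1 | 4,6‑dibromobenzene‑1,3‑diol (4,6‑dibromoresorcinol) | Oc1cc(O)c(Br)cc1Br | starting material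
2 | 1,5‑dibromo‑2,4‑bis(triisopropylsilyloxy)benzene | CC(C)[Si](Oc1cc(O[Si](C(C)C)(C(C)C)C(C)C)c(Br)cc1Br)(C(C)C)C(C)C | intermediate
3 | 1‑bromo‑3‑methylbut‑2‑ene (prenyl bromide) | CC(C)=CCBr | starting material
4 | [5‑bromo‑2,4‑bis(triisopropylsilyloxy)phenyl]lithium | [Li]c1cc(Br)c(O[Si](C(C)C)(C(C)C)C(C)C)cc1O[Si](C(C)C)(C(C)C)C(C)C | intermediate (not isolated)
5 | 1‑bromo‑5‑(3‑methylbut‑2‑en‑1‑yl)‑2,4‑bis(triisopropylsilyloxy)benzene | CC(C)=CCc1cc(Br)c(O[Si](C(C)C)(C(C)C)C(C)C)cc1O[Si](C(C)C)(C(C)C)C(C)C | intermediate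
6 | 1‑(2‑fluoro‑4‑hydroxyphenyl)ethan‑1‑one | CC(=O)c1ccc(O)cc1F | starting material
7 | 4‑acetyl‑3‑fluorophenyl 4‑methylbenzenesulfonate | CC(=O)c1ccc(OS(=O)(=O)c2ccc(C)cc2)cc1F | intermediate
8 | 1‑(2‑fluoro‑4‑tosyloxyphenyl)‑2‑[5‑(3‑methylbut‑2‑en‑1‑yl)‑2,4‑bis(triisopropylsilyloxy)phenyl]ethan‑1‑one | CC(C)=CCc1cc(CC(=O)c2ccc(OS(=O)(=O)c3ccc(C)cc3)cc2F)c(O[Si](C(C)C)(C(C)C)C(C)C)cc1O[Si](C(C)C)(C(C)C)C(C)C | intermediate
9 | 3‑methylbut‑2‑enal (prenal) | CC(C)=CC=O | starting material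
10 | 2‑[2,4‑dihydroxy‑5‑(3‑methylbut‑2‑en‑1‑yl)phenyl]‑1‑(2‑fluoro‑4‑tosyloxyphenyl)ethan‑1‑one (present as cesium phenoxide) | CC(C)=CCc1cc(CC(=O)c2ccc(OS(=O)(=O)c3ccc(C)cc3)cc2F)c(O)cc1O | intermediate (not isolated)
11 | 3‑hydroxy‑2‑(3‑methylbut‑2‑en‑1‑yl)‑10‑oxo‑10,11‑dihydrodibenzo[b,f]oxepin‑7‑yl 4‑methylbenzenesulfonate | CC(C)=CCc1cc2c(cc1O)Oc1cc(OS(=O)(=O)c3ccc(C)cc3)ccc1C(=O)C2 | intermediate (not isolated)
12 | (11Z)‑3‑hydroxy‑11‑(3‑methylbut‑2‑en‑1‑ylidene)‑2‑(3‑methylbut‑2‑en‑1‑yl)‑10‑oxo‑10,11‑dihydrodibenzo[b,f]oxepin‑7‑yl 4‑methylbenzenesulfonate | O=C1c2ccc(OS(=O)(=O)c3ccc(C)cc3)cc2Oc2cc(O)c(CC=C(C)C)cc2/C1=C/C=C(C)C | intermediate (not isolated)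
13 | ring B 4‑methylbenzenesulfonate of the target (2,2‑dimethyl‑2H‑pyran fused across C10–C11 of the dibenzo[b,f]oxepine with the pyran O on C10; ring A free OH and prenyl; ring B OTs) | CC(C)=CCc1cc2c(cc1O)Oc1cc(OS(=O)(=O)c3ccc(C)cc3)ccc1C1=C2C=CC(C)(C)O1 | intermediate
14 | target | CC(C)=CCc1cc2c(cc1O)Oc1cc(O)ccc1C1=C2C=CC(C)(C)O1 | target

**Totals**
Total step count: 6. Longest linear sequence: 5 (steps 1, 2, 4, 5, 6).

**Steps most likely to fail, with fallbacks**

Step 5 is the riskiest. The tosylate must outlast the phenoxide stage, and the Knoevenagel/oxa‑6π annulation is unproven on a mono‑ketone in this pot. The fallback sets out from 8 and runs only the first stage (CsF, DMF, 70 °C), isolating oxepinone tosylate 11. Its phenoxide‑enolate (LiN(SiMe3)2, 2.2 equiv, THF, −78 °C) is then added to prenal 9 in a directed aldol addition. This gives the β‑hydroxy ketone 3‑hydroxy‑11‑(1‑hydroxy‑3‑methylbut‑2‑en‑1‑yl)‑2‑(3‑methylbut‑2‑en‑1‑yl)‑10‑oxo‑10,11‑dihydrodibenzo[b,f]oxepin‑7‑yl 4‑methylbenzenesulfonate F1 as a diastereomer mixture. Pyridinium p‑toluenesulfonate in toluene at 60 °C ionises its allylic alcohol, so the enol oxygen closes on the dimethyl‑substituted terminus (or it dehydrates to 12 and electrocyclises). The fallback comes back to the route at 13.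

Step 4 is next. The bromide is electron‑rich and flanked by a bulky silyl ether, so enolate arylation may stall. The fallback reverses the polarity of the coupling and sets out from 5 and 7. Bromide 5 is converted (n‑BuLi, THF, −78 °C; then 2‑isopropoxy‑4,4,5,5‑tetramethyl‑1,3,2‑dioxaborolane) into the boronate 4,4,5,5‑tetramethyl‑2‑[5‑(3‑methylbut‑2‑en‑1‑yl)‑2,4‑bis(triisopropylsilyloxy)phenyl]‑1,3,2‑dioxaborolane F2. Ketone 7 is brominated (PhNMe3Br3, THF, rt) to the α‑bromo ketone 4‑(2‑bromoacetyl)‑3‑fluorophenyl 4‑methylbenzenesulfonate F3. A Suzuki coupling of F2 with F3 (Pd(OAc)2, P(o‑tol)3, K3PO4, THF/H2O, rt) comes back to the route at 8.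

Step 6 is third. Hot hydroxide could attack the small equilibrium amount of ring‑opened oxatriene and undo the pyran by retro‑aldol cleavage. The fallback moves the deprotection ahead of pyran formation and sets out from 8. The first stage of step 5 alone gives isolated 11, whose tosylate is para to the ketone and is cleaved at room temperature (LiOH, THF/H2O). This gives 3,7‑dihydroxy‑2‑(3‑methylbut‑2‑en‑1‑yl)dibenzo[b,f]oxepin‑10(11H)‑one F4. Its annulation with prenal 9 (EDDA, DMF, 60 °C) comes back to the route at 14, so the finished pyran never meets hot base.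

**Further compounds**
F1 | step 5 | 3‑hydroxy‑11‑(1‑hydroxy‑3‑methylbut‑2‑en‑1‑yl)‑2‑(3‑methylbut‑2‑en‑1‑yl)‑10‑oxo‑10,11‑dihydrodibenzo[b,f]oxepin‑7‑yl 4‑methylbenzenesulfonate (racemic diastereomer mixture) | CC(C)=CCc1cc2c(cc1O)Oc1cc(OS(=O)(=O)c3ccc(C)cc3)ccc1C(=O)C2C(O)C=C(C)C
F2 | step 4 | 4,4,5,5‑tetramethyl‑2‑[5‑(3‑methylbut‑2‑en‑1‑yl)‑2,4‑bis(triisopropylsilyloxy)phenyl]‑1,3,2‑dioxaborolane | CC(C)=CCc1cc(B2OC(C)(C)C(C)(C)O2)c(O[Si](C(C)C)(C(C)C)C(C)C)cc1O[Si](C(C)C)(C(C)C)C(C)C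
F3 | step 4 | 4‑(2‑bromoacetyl)‑3‑fluorophenyl 4‑methylbenzenesulfonate | O=C(CBr)c1ccc(OS(=O)(=O)c2ccc(C)cc2)cc1F
F4 | step 6 | 3,7‑dihydroxy‑2‑(3‑methylbut‑2‑en‑1‑yl)dibenzo[b,f]oxepin‑10(11H)‑one | CC(C)=CCc1cc2c(cc1O)Oc1cc(O)ccc1C(=O)C2
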